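## Retrosynthetic overview

1. The strategy rests on the cis C3=C4 alkene of the 2H-pyran ring. It lies between aromatic C4a and the quaternary stereocentre C2. The C2–O1 bond is allylic, and the O1–C2–C3=C4–C4a–C8a array can open electrocyclically, so this ring is closed last, under neutral, cool and dark conditions.
2. C3=C4 is cut by retro-metathesis to the styrenyl tertiary allyl ether 9. The pyran is the only ring built, and it is closed onto the purchased benzene ring.
3. C2–O1 is cut to vinylphenol 6 and solanesyl methyl carbonate 8. Asymmetric Pd O-allylation at the substituted allyl terminus sets C2 as R and turns C1–C2 of solanesol into the C2 vinyl group.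
4. Vinylphenol 6 comes from 2,3-dimethylhydroquinone by mono-silylation, ortho-formylation and methylenation. Buffered desilylation ends the route.

Key step: step 6

Assumption: the (R,R)-ligand with the (E)-carbonate is taken to give (R)-9. The sense is to be confirmed at 9 by correlation with ether made from epoxidation-derived (R)-isosolanesol, and the (S,S)-ligand is used if it proves opposite.

## Route

Step 1
Reactants: 1 2,3-dimethylhydroquinone
Product: 2 4-(tert-butyldimethylsilyloxy)-2,3-dimethylphenol
Conditions: TBSCl (0.95 equiv), imidazole, DMF, 0 °C → rt, Ar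
Reagents that add atoms: tert-butyldimethylsilyl chloride, CC(C)(C)[Si](C)(C)Cl
Why: The two hydroxyl groups of 1 are symmetry-equivalent, so silylation with a slight deficit of TBSCl is a statistical mono-protection with no regiochemical question, and the bis-ether and unreacted 1 can be separated and recycled.

Step 2
Reactants: 2 4-(tert-butyldimethylsilyloxy)-2,3-dimethylphenol
Product: 4 5-(tert-butyldimethylsilyloxy)-2-hydroxy-3,4-dimethylbenzaldehyde, via salicyl alcohol 3 (not isolated)
Conditions: MgCl2, Et3N, (CH2O)n, MeCN, reflux; then cold 1 M HCl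
Reagents that add atoms: paraformaldehyde (as formaldehyde), C=O
Why: In this Casnati–Skattebøl ortho-formylation the magnesium phenoxide delivers formaldehyde only ortho to the free OH, where just one position is open, a second formaldehyde then oxidises the salicyl alcohol by Oppenauer-type hydride transfer, and the amine-buffered medium should leave the aryl silyl ether intact.

Step 3
Reactants: 4 5-(tert-butyldimethylsilyloxy)-2-hydroxy-3,4-dimethylbenzaldehyde; 5 methyltriphenylphosphonium bromide
Product: 6 4-(tert-butyldimethylsilyloxy)-2,3-dimethyl-6-vinylphenol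
Conditions: 5 (2.6 equiv), KOtBu (2.5 equiv), THF, 0 °C; then 4, 0 °C → rt; aq NH4Cl; used promptly
Reagents that add atoms: methyltriphenylphosphonium bromide 5, C[P+](c1ccccc1)(c1ccccc1)c1ccccc1.[Br-]
Why: This is a Wittig methylenation of a salicylaldehyde with excess ylide, in which the first equivalent is consumed by the phenolic O–H, and keeping the salt in excess over the base leaves no free alkoxide to attack the silyl ether.

Step 4
Reactants: 7 all-E-solanesol
Product: 8 all-E-solanesyl methyl carbonate
Conditions: ClCO2Me, pyridine, CH2Cl2, 0 °C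
Reagents that add atoms: methyl chloroformate, COC(=O)Cl
Why: O-acylation of the primary allylic alcohol with a chloroformate under pyridine breaks no C–O bond, so neither allylic transposition nor loss of the 2E geometry is expected.

Step 5
Reactants: 6 4-(tert-butyldimethylsilyloxy)-2,3-dimethyl-6-vinylphenol; 8 all-E-solanesyl methyl carbonate
Product: 9 (R)-4-(tert-butyldimethylsilyloxy)-2,3-dimethyl-6-vinylphenyl isosolanesyl ether (tertiary ether; the C2 carbon carries methyl, vinyl, aryloxy and the all-E octaprenyl-derived chain)
Conditions: Pd2(dba)3·CHCl3 (2.5 mol %), (R,R)-DACH-phenyl Trost ligand (7.5 mol %), CH2Cl2, 0 °C → rt, Ar, dark; stopped when 8 is consumed; Et3N-deactivated silica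
Reagents that add atoms: none
Why: This is a palladium-catalysed asymmetric allylic alkylation (Tsuji–Trost type) of a phenol with an (E)-trisubstituted allyl carbonate, known to give tertiary aryl ethers from geranyl-type carbonates: ionisation with loss of CO2 and methoxide (which deprotonates 6) gives a syn π-allyl complex whose two faces interconvert through the σ-bound CH2 terminus without loss of E geometry, and outer-sphere attack of the phenoxide anti to palladium at the more substituted, more cationic terminus of the complex favoured by the ligand pocket sets C2 as R and leaves the former C1–C2 unit as the vinyl group.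

Step 6
Reactants: 9 (R)-styrenyl isosolanesyl ether
Product: 10 (R)-O-tert-butyldimethylsilyl plastochromenol-8
Conditions: Grubbs II (5 mol %), CH2Cl2 (5 mM), 30 °C, Ar sparge, dark; ethyl vinyl ether quench
Reagents that add atoms: none
Why: The active ruthenium species exchanges its alkylidene at the terminal CH2 of the styrene, the aryl-substituted alkylidene adds across the C2 vinyl group in an intramolecular [2+2], and cycloreversion of the ruthenacyclobutane gives C3=C4 plus a Ru=CH2 carrier that returns to the next styrene with release of ethylene. The closest known reaction is the Ru-catalysed ring-closing metathesis of 2-vinylaryl allyl ethers, 1,1-disubstituted allyl ethers included, to 2H-chromenes. The pyran ring closes as a six-membered ring by alkene–alkene metathesis between the benzylic CH (C4) and the vinyl CH (C3), and the ring size allows only the cis alkene. No stereocentre is formed, and C2 stays R because no bond to it is broken and the medium is neutral, near room temperature and dark, so neither C2–O1 ionisation nor electrocyclic opening should operate. The step needs six-ring closure to win over cyclopentene formation between the C2 vinyl and C3'=C4' and over any reaction of the eight trisubstituted alkenes; the styrene is the only accessible monosubstituted alkene, the vinyl group next to fully substituted, hydroxyl-free C2 loads slowly, and a catalyst that did load there would still close faster onto the monosubstituted styrene than onto a trisubstituted alkene, which would have to expel a disubstituted alkylidene. The C8 methyl group and the tertiary O-alkyl group weaken O→Ru chelation in the benzylidene, so the catalyst should not rest as a Hoveyda-type chelate.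

Step 7
Reactants: 10 (R)-O-tert-butyldimethylsilyl plastochromenol-8
Product: 11 (R)-plastochromenol-8
Conditions: TBAF, AcOH (1:1), THF, 0 °C, Ar, dark
Reagents that add atoms: none
Why: Fluoride-induced cleavage of the aryl silyl ether is fast at 0 °C, and the acetic acid buffer protonates the phenoxide as it forms, so oxidation of the electron-rich phenoxide and base- or acid-promoted opening at C2–O1 are avoided and C2 stays R.

## Compound list

1 | 2,3-dimethylhydroquinone | Cc1c(O)ccc(O)c1C | starting material
2 | 4-(tert-butyldimethylsilyloxy)-2,3-dimethylphenol | Cc1c(O)ccc(O[Si](C)(C)C(C)(C)C)c1C | intermediate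
3 | 4-(tert-butyldimethylsilyloxy)-6-(hydroxymethyl)-2,3-dimethylphenol (salicyl alcohol, present as magnesium salt, not isolated) | OCc1cc(O[Si](C)(C)C(C)(C)C)c(C)c(C)c1O | intermediate
4 | 5-(tert-butyldimethylsilyloxy)-2-hydroxy-3,4-dimethylbenzaldehyde | O=Cc1cc(O[Si](C)(C)C(C)(C)C)c(C)c(C)c1O | intermediate
5 | methyltriphenylphosphonium bromide | C[P+](c1ccccc1)(c1ccccc1)c1ccccc1.[Br-] | starting material
6 | 4-(tert-butyldimethylsilyloxy)-2,3-dimethyl-6-vinylphenol | C=Cc1cc(O[Si](C)(C)C(C)(C)C)c(C)c(C)c1O | intermediate
7 | all-E-solanesol | CC(C)=CCC/C(C)=C/CC/C(C)=C/CC/C(C)=C/CC/C(C)=C/CC/C(C)=C/CC/C(C)=C/CC/C(C)=C/CC/C(C)=C/CO | starting material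
8 | all-E-solanesyl methyl carbonate | CC(C)=CCC/C(C)=C/CC/C(C)=C/CC/C(C)=C/CC/C(C)=C/CC/C(C)=C/CC/C(C)=C/CC/C(C)=C/CC/C(C)=C/COC(=O)OC | intermediate
9 | (R)-4-(tert-butyldimethylsilyloxy)-2,3-dimethyl-6-vinylphenyl (6E,10E,14E,18E,22E,26E,30E)-3,7,11,15,19,23,27,31,35-nonamethylhexatriaconta-1,6,10,14,18,22,26,30,34-nonaen-3-yl ether | CC(C)=CCC/C(C)=C/CC/C(C)=C/CC/C(C)=C/CC/C(C)=C/CC/C(C)=C/CC/C(C)=C/CC/C(C)=C/CC[C@](C)(C=C)Oc1c(C=C)cc(O[Si](C)(C)C(C)(C)C)c(C)c1C | intermediate
10 | (R)-O-tert-butyldimethylsilyl plastochromenol-8 | CC(C)=CCC/C(C)=C/CC/C(C)=C/CC/C(C)=C/CC/C(C)=C/CC/C(C)=C/CC/C(C)=C/CC/C(C)=C/CC[C@]1(C)C=Cc2cc(O[Si](C)(C)C(C)(C)C)c(C)c(C)c2O1 | intermediate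
11 | (R)-plastochromenol-8 | CC(C)=CCC/C(C)=C/CC/C(C)=C/CC/C(C)=C/CC/C(C)=C/CC/C(C)=C/CC/C(C)=C/CC/C(C)=C/CC[C@]1(C)C=Cc2cc(O)c(C)c(C)c2O1 | target

## Step count and risks

Total step count: 7.
Longest linear sequence: 6 (steps 1, 2, 3, 5, 6, 7). The solanesol branch joins after step 4.

**Step 6 (key step).**
- What may go wrong: the catalyst may engage the C2 vinyl group first and close onto the neighbouring C3'=C4' alkene, a five-ring closure that cuts off the polyprenyl tail. Alternatively, turnover may stall at an O-chelated benzylidene, so that slow scrambling of the trisubstituted alkenes takes over.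
- Fallback: relay ring-closing metathesis, which fixes the site of catalyst loading through the substrate. It sets out from aldehyde 4 and comes back at 10.
- Wittig olefination of 4 with the ylide from hex-5-enyltriphenylphosphonium bromide should give (Z)-4-(tert-butyldimethylsilyloxy)-6-(hepta-1,6-dienyl)-2,3-dimethylphenol F1. The Pd-catalysed asymmetric O-allylation of step 5 with 8 should then give the (R)-relay ether F2.
- Ruthenium loads on the unhindered terminal alkene of the tether and expels cyclopentene. This places it on the benzylic carbon, from which only six-ring closure onto the C2 vinyl group is open, giving 10.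

**Step 5.**
- What may go wrong: attack of the doubly ortho-substituted phenoxide at the tertiary terminus may be slow. Linear O-allylation, β-hydride elimination of the π-allyl complex, Pd-mediated re-ionisation of the product or weak facial selectivity could then erode regio- and enantiopurity. A small residue of the minor enantiomer could be removed at 10 on a chiral stationary phase.
- Fallback: the stereocentre is taken from an epoxidation and transferred stereospecifically. It sets out from solanesol 7 and vinylphenol 6 and comes back at 9.
- Sharpless asymmetric epoxidation of 7 (Ti(OiPr)4, D-(−)-diethyl tartrate, TBHP, 4 Å sieves, CH2Cl2, −20 °C) touches only the allylic-alcohol alkene and should give (2R,3R)-2,3-epoxysolanesol F3.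
- Iodination (I2, PPh3, imidazole) should give (2S,3R)-2,3-epoxysolanesyl iodide F4. Zinc-induced reductive ring opening (Zn, THF/EtOH) should give (R)-isosolanesol F5 with the C3–O bond untouched.
- n-BuLi/ClCO2Me should give (R)-isosolanesyl methyl carbonate F6.
- Rhodium-catalysed enantiospecific allylic etherification (RhCl(PPh3)3, P(OMe)3, sodium phenoxide of 6 from NaHMDS, THF, 0 °C → rt) should substitute at the carbon that bore the leaving group with net retention, giving 9.
- Status of the last step: it combines two features established separately, namely etherification of secondary carbonates with ortho,ortho'-disubstituted phenoxides and stereospecific substitution of tertiary carbonates with carbon nucleophiles.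

**Step 3.**
- What may go wrong: phenoxide-mediated migration or loss of the silyl group during the Wittig reaction, and oligomerisation of the electron-rich vinylphenol on isolation.
- Fallback: the free vinylphenol is avoided by making the ether first. It sets out from aldehyde 4 and comes back at 9.
- The asymmetric O-allylation of step 5 is run on 4 with 8 and should give (R)-5-(tert-butyldimethylsilyloxy)-2-(isosolanesyloxy)-3,4-dimethylbenzaldehyde F7. Wittig methylenation of this neutral aldehyde with a small excess of ylide from 5 then gives 9.

## Further compounds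

F1 | step 6 | (Z)-4-(tert-butyldimethylsilyloxy)-6-(hepta-1,6-dienyl)-2,3-dimethylphenol | C=CCCC/C=C\c1cc(O[Si](C)(C)C(C)(C)C)c(C)c(C)c1O
F2 | step 6 | (R)-relay ether: 4-(tert-butyldimethylsilyloxy)-6-[(Z)-hepta-1,6-dienyl]-2,3-dimethylphenyl isosolanesyl ether | CC(C)=CCC/C(C)=C/CC/C(C)=C/CC/C(C)=C/CC/C(C)=C/CC/C(C)=C/CC/C(C)=C/CC/C(C)=C/CC[C@](C)(C=C)Oc1c(/C=C\CCCC=C)cc(O[Si](C)(C)C(C)(C)C)c(C)c1C
F3 | step 5 | (2R,3R)-2,3-epoxysolanesol | CC(C)=CCC/C(C)=C/CC/C(C)=C/CC/C(C)=C/CC/C(C)=C/CC/C(C)=C/CC/C(C)=C/CC/C(C)=C/CC[C@@]1(C)O[C@@H]1CO
F4 | step 5 | (2S,3R)-2,3-epoxysolanesyl iodide | CC(C)=CCC/C(C)=C/CC/C(C)=C/CC/C(C)=C/CC/C(C)=C/CC/C(C)=C/CC/C(C)=C/CC/C(C)=C/CC[C@@]1(C)O[C@@H]1CI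
F5 | step 5 | (R)-isosolanesol | CC(C)=CCC/C(C)=C/CC/C(C)=C/CC/C(C)=C/CC/C(C)=C/CC/C(C)=C/CC/C(C)=C/CC/C(C)=C/CC[C@](C)(C=C)O
F6 | step 5 | (R)-isosolanesyl methyl carbonate | CC(C)=CCC/C(C)=C/CC/C(C)=C/CC/C(C)=C/CC/C(C)=C/CC/C(C)=C/CC/C(C)=C/CC/C(C)=C/CC[C@](C)(C=C)OC(=O)OC
F7 | step 3 | (R)-5-(tert-butyldimethylsilyloxy)-2-(isosolanesyloxy)-3,4-dimethylbenzaldehyde | CC(C)=CCC/C(C)=C/CC/C(C)=C/CC/C(C)=C/CC/C(C)=C/CC/C(C)=C/CC/C(C)=C/CC/C(C)=C/CC[C@](C)(C=C)Oc1c(C=O)cc(O[Si](C)(C)C(C)(C)C)c(C)c1C
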